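**Retrosynthetic overview** (germacranolide numbering: ring carbons C1–C10, lactone unit C11(=C13)–C12(=O)–O–C6, C14 on C10, C15 on C4, ether oxygen between C1 and C5)
1. Last operations: epoxidation of an exocyclic C4=C15 alkene, oxidation of a C14 alcohol to the aldehyde and methacrylation of C8-OH, all on the bridged bicyclic alcohol delivered by the key step.
2. Key disconnection: C7–C8 and C1–C10 are made in one flask by a Lewis-acid-relayed formal [7+3] annulation of an oxane methyl acetal carrying a 3-(tributylstannylmethyl)butenolide with (Z)-4-silyloxy-3-(trimethylsilyl)but-2-enal (C8 = aldehyde, C10 = vinylsilane carbon).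
3. Enabling feature: C1 is the oxane carbon next to the ring oxygen (an acetal in the precursor, hence a cyclic oxocarbenium ion); C7 is the β-carbon of the butenolide ring whose α-carbon C11 bears C13–Sn (a latent α-methylene lactone); the ring oxygen ties C1 to C5, so the C5–C6–C7 arm can reach C1 only on the cis face.
4. The annulation precursor comes from furans: vinylogous Mukaiyama aldol (C5–C6) of a 3-(silyloxymethyl)-2-silyloxyfuran with furfural, then Achmatowicz ring expansion (furan to oxane with C1 acetal and C4 ketone) merged with a Sharpless kinetic resolution.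
5. Ring order: butenolide (step 4), oxane (step 5), ten-membered carbocycle with the 1,5-ether bridge and the α-methylene lactone (step 16), spiro-epoxide (step 20).

Key step: step 16

Remark on the chemistry: the acetal carbon C1 of all monocyclic oxane intermediates is carried as an anomeric mixture and is written without configuration in the SMILES, because it is planarised in the key step. The kinetic resolution is assumed to follow the empirical rule for 2-furylcarbinols.

**Step 1**
Reactants: 1 furan-3-ylmethanol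
Product: 2 tert-butyl(furan-3-ylmethoxy)dimethylsilane
Conditions: TBSCl, imidazole, DMF, rt
Reagents that add atoms: tert-butyldimethylsilyl chloride, CC(C)(C)[Si](C)(C)Cl
Why: Standard imidazole-mediated O-silylation of a primary alcohol; no stereocentre is involved.

**Step 2**
Reactants: 2 tert-butyl(furan-3-ylmethoxy)dimethylsilane
Product: 4 3-({[tert-butyl(dimethyl)silyl]oxy}methyl)furan-2(5H)-one, via furan-2-ylboronate ester 3 (not isolated)
Conditions: n-BuLi, THF, −78 → −20 °C; B(OMe)3, −78 °C → rt; then 30% H2O2, AcOH, 0 °C → rt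
Reagents that add atoms: hydrogen peroxide, OO
Why: Oxygen-directed lithiation at furan C2, borylation and oxidative C–B cleavage give the 2-hydroxyfuran, which tautomerises to the butenolide; the lithiation is kept cold and free of HMPA so that the 1,4 O→C silyl shift does not compete.

**Step 3**
Reactants: 4 3-({[tert-butyl(dimethyl)silyl]oxy}methyl)furan-2(5H)-one
Product: 5 tert-butyl{[3-({[tert-butyl(dimethyl)silyl]oxy}methyl)furan-2-yl]oxy}dimethylsilane
Conditions: TBSOTf, Et3N, CH2Cl2, 0 °C
Reagents that add atoms: tert-butyldimethylsilyl triflate, CC(C)(C)[Si](C)(C)OS(=O)(=O)C(F)(F)F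
Why: Soft enolisation with O-silylation converts the butenolide into the aromatic 2-silyloxyfuran, the dienolate equivalent for the next step.

**Step 4**
Reactants: 5 tert-butyl{[3-({[tert-butyl(dimethyl)silyl]oxy}methyl)furan-2-yl]oxy}dimethylsilane; 6 furan-2-carbaldehyde
Product: 7 rac-(5S)-3-({[tert-butyl(dimethyl)silyl]oxy}methyl)-5-[(R)-furan-2-yl(hydroxy)methyl]furan-2(5H)-one (threo racemate)
Conditions: BF3·OEt2, CH2Cl2, −78 °C; aq NaHCO3
Reagents that add atoms: none
Why: Vinylogous Mukaiyama aldol reaction at furan C5 through an open transition state, which for Lewis-acid-promoted additions of 2-silyloxyfurans to aldehydes should favour the threo (5S*,1′R*) adduct; the erythro isomer is to be removed by chromatography.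

**Step 5**
Reactants: 7 rac-(5S)-3-({[tert-butyl(dimethyl)silyl]oxy}methyl)-5-[(R)-furan-2-yl(hydroxy)methyl]furan-2(5H)-one
Product: 8 (5S)-3-({[tert-butyl(dimethyl)silyl]oxy}methyl)-5-[(2R)-6-hydroxy-3-oxo-3,6-dihydro-2H-pyran-2-yl]furan-2(5H)-one (both anomers)
Conditions: Ti(OiPr)4, D-(−)-diisopropyl tartrate, t-BuOOH (0.5 equiv), 4 Å MS, CH2Cl2, −20 °C
Reagents that add atoms: tert-butyl hydroperoxide, CC(C)(C)OO
Why: Sharpless kinetic resolution of a 2-furylcarbinol merged with the Achmatowicz rearrangement: with the D-tartrate the (R)-carbinol should be the fast enantiomer and is ring-expanded to the pyranone with its carbinol centre (C5) intact, while the (5R,1′S)-enantiomer stays behind and is separated.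

**Step 6**
Reactants: 8 (5S)-3-({[tert-butyl(dimethyl)silyl]oxy}methyl)-5-[(2R)-6-hydroxy-3-oxo-3,6-dihydro-2H-pyran-2-yl]furan-2(5H)-one
Product: 9 (5S)-3-({[tert-butyl(dimethyl)silyl]oxy}methyl)-5-[(2R)-6-methoxy-3-oxo-3,6-dihydro-2H-pyran-2-yl]furan-2(5H)-one (both anomers)
Conditions: MeI, Ag2O, MeCN, rt, dark
Reagents that add atoms: iodomethane, CI
Why: Purdie-type O-methylation of the lactol hydroxyl under near-neutral conditions gives the methyl acetal without enolising the β-acyloxy ketone.

**Step 7**
Reactants: 9 (5S)-3-({[tert-butyl(dimethyl)silyl]oxy}methyl)-5-[(2R)-6-methoxy-3-oxo-3,6-dihydro-2H-pyran-2-yl]furan-2(5H)-one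
Product: 10 (5S)-3-({[tert-butyl(dimethyl)silyl]oxy}methyl)-5-[(2R)-6-methoxy-3-oxooxan-2-yl]furan-2(5H)-one
Conditions: H2 (1 atm), RhCl(PPh3)3 (5 mol %), benzene/EtOH, rt
Reagents that add atoms: none
Why: Homogeneous hydrogenation with RhCl(PPh3)3 should reduce the cis-disubstituted enone alkene and leave the trisubstituted butenolide alkene, the acetal and the allylic silyl ether untouched.

**Step 8**
Reactants: 10 (5S)-3-({[tert-butyl(dimethyl)silyl]oxy}methyl)-5-[(2R)-6-methoxy-3-oxooxan-2-yl]furan-2(5H)-one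
Product: 11 (5S)-3-({[tert-butyl(dimethyl)silyl]oxy}methyl)-5-[(2S)-6-methoxy-3-methylideneoxan-2-yl]furan-2(5H)-one
Conditions: Zn, CH2Br2, TiCl4, THF (reagent pre-formed at 0 °C); then 10, CH2Cl2, 0 °C → rt
Reagents that add atoms: dibromomethane, BrCBr
Why: Takai–Lombardo methylenation is non-basic and ketone-selective, so the C4 ketone becomes the exocyclic alkene without epimerising C5, eliminating the β-acyloxy group or touching the lactone (the descriptor at C5 changes by priority only).

**Step 9**
Reactants: 11 (5S)-3-({[tert-butyl(dimethyl)silyl]oxy}methyl)-5-[(2S)-6-methoxy-3-methylideneoxan-2-yl]furan-2(5H)-one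
Product: 12 (5S)-3-(hydroxymethyl)-5-[(2S)-6-methoxy-3-methylideneoxan-2-yl]furan-2(5H)-one
Conditions: HF·pyridine, pyridine, THF, 0 °C → rt
Reagents that add atoms: none
Why: Buffered fluoride cleavage of the primary allylic silyl ether, which the methyl acetal and the butenolide should tolerate.

**Step 10**
Reactants: 12 (5S)-3-(hydroxymethyl)-5-[(2S)-6-methoxy-3-methylideneoxan-2-yl]furan-2(5H)-one
Product: 13 (5S)-3-(bromomethyl)-5-[(2S)-6-methoxy-3-methylideneoxan-2-yl]furan-2(5H)-one
Conditions: CBr4, PPh3, CH2Cl2, 0 °C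
Reagents that add atoms: carbon tetrabromide, BrC(Br)(Br)Br
Why: Appel bromination of the primary allylic alcohol under neutral conditions (SN2 at C13).

**Step 11**
Reactants: 13 (5S)-3-(bromomethyl)-5-[(2S)-6-methoxy-3-methylideneoxan-2-yl]furan-2(5H)-one
Product: 14 (5S)-5-[(2S)-6-methoxy-3-methylideneoxan-2-yl]-3-[(tributylstannyl)methyl]furan-2(5H)-one
Conditions: Bu3SnSnBu3, Pd2(dba)3 (2.5 mol %), THF, rt
Reagents that add atoms: hexabutylditin, CCCC[Sn](CCCC)(CCCC)[Sn](CCCC)(CCCC)CCCC
Why: Stannylation of an allylic bromide with a distannane, catalysed by zerovalent palladium, through a 2-acyl π-allylpalladium intermediate; tin should go to the unhindered primary terminus C13, which is also the thermodynamic allylstannane (conjugated endocyclic alkene).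

**Step 12**
Reactants: 15 but-2-yne-1,4-diol
Product: 16 4-{[tert-butyl(dimethyl)silyl]oxy}but-2-yn-1-ol
Conditions: NaH (1.0 equiv), THF, 0 °C; TBSCl (1.0 equiv), 0 °C → rt
Reagents that add atoms: tert-butyldimethylsilyl chloride, CC(C)(C)[Si](C)(C)Cl
Why: Monosilylation of a symmetric diol through its sparingly soluble mono-sodium alkoxide.

**Step 13**
Reactants: 16 4-{[tert-butyl(dimethyl)silyl]oxy}but-2-yn-1-ol
Product: 17 (2Z)-4-{[tert-butyl(dimethyl)silyl]oxy}-3-iodobut-2-en-1-ol
Conditions: NaAlH2(OCH2CH2OMe)2, Et2O, 0 °C → rt; then I2, THF, −78 → 0 °C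
Reagents that add atoms: iodine, II
Why: Hydroxyl-directed trans-hydroalumination of the propargylic alcohol puts aluminium on the distal carbon (the future C10) anti to the delivered hydride, and iodinolysis with retention gives the (Z)-γ-iodo allylic alcohol.

**Step 14**
Reactants: 17 (2Z)-4-{[tert-butyl(dimethyl)silyl]oxy}-3-iodobut-2-en-1-ol
Product: 19 (2Z)-4-{[tert-butyl(dimethyl)silyl]oxy}-3-(trimethylsilyl)but-2-en-1-ol, via trimethylsilyl ether 18 (not isolated)
Conditions: n-BuLi, THF, −78 °C; Me3SiCl; then t-BuLi (2 equiv), −78 → 0 °C; aq NH4Cl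
Reagents that add atoms: chlorotrimethylsilane, C[Si](C)(C)Cl
Why: Iodine–lithium exchange on the O-silylated vinyl iodide triggers a [1,4]-retro-Brook (O→C) silyl migration with retention of alkene geometry, placing silicon cis to the carbinol carbon.

**Step 15**
Reactants: 19 (2Z)-4-{[tert-butyl(dimethyl)silyl]oxy}-3-(trimethylsilyl)but-2-en-1-ol
Product: 20 (2Z)-4-{[tert-butyl(dimethyl)silyl]oxy}-3-(trimethylsilyl)but-2-enal
Conditions: MnO2, CH2Cl2, rt
Reagents that add atoms: none
Why: Allylic oxidation with MnO2 stops at the aldehyde under neutral conditions and should keep the alkene geometry (the silyloxymethyl group is trans to the formyl group, so no lactol can form).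

**Step 16**
Reactants: 14 (5S)-5-[(2S)-6-methoxy-3-methylideneoxan-2-yl]-3-[(tributylstannyl)methyl]furan-2(5H)-one; 20 (2Z)-4-{[tert-butyl(dimethyl)silyl]oxy}-3-(trimethylsilyl)but-2-enal
Product: 22 (1R,5S,6S,7R,8R,9Z)-14-{[tert-butyl(dimethyl)silyl]oxy}-1,5-epoxy-8-hydroxygermacra-4(15),9,11(13)-trien-12,6-olide, via open-chain homoallylic alcohol 21 (not isolated)
Conditions: 20 (1.5 equiv), BF3·OEt2, 2,6-di-tert-butyl-4-methylpyridine, CH2Cl2, −78 °C; then Me3SiOTf, dilution to 0.005 M, −78 → −20 °C; aq NaHCO3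
Reagents that add atoms: none
Why: Proposed new method: the BF3-complexed aldehyde of 20 should be attacked at −78 °C by the γ-carbon C7 of the 2-(stannylmethyl)butenolide in an anti-SE2′ allylstannane addition (C7–C8, unveiling the α-methylene lactone of 21, held as its boron alkoxide), after which Me3SiOTf ionises the methyl acetal to the six-membered oxocarbenium ion, which the tethered vinylsilane captures at its silicon-bearing carbon (C1–C10) with loss of the silyl group. The closest known reactions are the Lewis-acid (Hosomi–Sakurai-type) allylation of aldehydes with 2-(stannylmethyl)acrylates and the acetal-initiated vinylsilane-terminated cyclisation that gives allylically unsaturated oxocenes; their union in one flask as a formal [7+3] annulation onto a cyclic oxocarbenium ion is the new element. The ring closure is an 8-endo cation–π cyclisation with respect to the oxocene ring O–C1–C10=C9–C8–C7–C6–C5, which at the same time closes the ten-membered carbocycle and creates the 11-oxabicyclo[5.3.1] core. C7 is set by attack on the butenolide face anti to the oxanyl group at C6 (trans lactone), C8 by the open antiperiplanar transition state of the E-locked allylstannane (C6 and O8 syn, 8R), C1 by delivery from the C5 arm (only the cis-2,6 bridge can form), and the C9=C10 geometry by ipso substitution with retention. The step needs chemoselectivity (the allylstannane must be consumed by the aldehyde before any oxocarbenium ion exists, otherwise C7 would close a five-membered ring onto C1) and site selectivity at C10: the first should be secured by the inertness of the 2-methoxyoxane to BF3·OEt2 at −78 °C and the late addition of Me3SiOTf, the second by the β-silicon effect, and conjugate addition to 20 is blocked because its β-carbon is fully substituted.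

**Step 17**
Reactants: 22 (1R,5S,6S,7R,8R,9Z)-14-{[tert-butyl(dimethyl)silyl]oxy}-1,5-epoxy-8-hydroxygermacra-4(15),9,11(13)-trien-12,6-olide
Product: 23 (1R,5S,6S,7R,8R,9Z)-14-{[tert-butyl(dimethyl)silyl]oxy}-1,5-epoxy-8-[(2-methylprop-2-enoyl)oxy]germacra-4(15),9,11(13)-trien-12,6-olide
Conditions: methacrylic anhydride, Et3N, DMAP (cat.), BHT (trace), CH2Cl2, 0 °C → rt
Reagents that add atoms: methacrylic anhydride, CC(=C)C(=O)OC(=O)C(C)=C
Why: DMAP-catalysed acylation of the secondary allylic alcohol with retention at C8, run directly on crude 22 at low temperature to outpace migration of the lactone from O6 to O8.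

**Step 18**
Reactants: 23 (1R,5S,6S,7R,8R,9Z)-14-{[tert-butyl(dimethyl)silyl]oxy}-1,5-epoxy-8-[(2-methylprop-2-enoyl)oxy]germacra-4(15),9,11(13)-trien-12,6-olide
Product: 24 (1R,5S,6S,7R,8R,9Z)-1,5-epoxy-14-hydroxy-8-[(2-methylprop-2-enoyl)oxy]germacra-4(15),9,11(13)-trien-12,6-olide
Conditions: HF·pyridine, pyridine, THF, 0 °C
Reagents that add atoms: none
Why: Buffered fluoride cleavage of the primary allylic silyl ether, which both esters, the Michael acceptors and the allylic ether should survive.

**Step 19**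
Reactants: 24 (1R,5S,6S,7R,8R,9Z)-1,5-epoxy-14-hydroxy-8-[(2-methylprop-2-enoyl)oxy]germacra-4(15),9,11(13)-trien-12,6-olide
Product: 25 (1R,5S,6S,7R,8R,9E)-1,5-epoxy-8-[(2-methylprop-2-enoyl)oxy]-14-oxogermacra-4(15),9,11(13)-trien-12,6-olide
Conditions: MnO2, CH2Cl2, rt
Reagents that add atoms: none
Why: Chemoselective MnO2 oxidation of the primary allylic alcohol to the enal with the alkene geometry of step 16 unchanged (the descriptor changes from Z to E by priority only).

**Step 20**
Reactants: 25 (1R,5S,6S,7R,8R,9E)-1,5-epoxy-8-[(2-methylprop-2-enoyl)oxy]-14-oxogermacra-4(15),9,11(13)-trien-12,6-olide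
Product: 26 (1R,4R,5R,6S,7R,8R,9E)-1,5:4,15-diepoxy-8-[(2-methylprop-2-enoyl)oxy]-14-oxogermacra-9,11(13)-dien-12,6-olide (CNP0257628.1)
Conditions: dimethyldioxirane (acetone solution, 1.1 equiv), CH2Cl2, −20 → 0 °C
Reagents that add atoms: dimethyldioxirane, CC1(C)OO1
Why: Electrophilic epoxidation picks the only electron-rich alkene (exocyclic C4=C15; the enal, the α-methylene lactone and the methacrylate are electron-poor) and should deliver oxygen to the face anti to the axial C5–C6 bond of the bridged oxane, setting C4 as R.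

**Compound list**
1 | furan-3-ylmethanol | OCc1ccoc1 | starting material
2 | tert-butyl(furan-3-ylmethoxy)dimethylsilane | CC(C)(C)[Si](C)(C)OCc1ccoc1 | intermediate
3 | dimethyl [3-({[tert-butyl(dimethyl)silyl]oxy}methyl)furan-2-yl]boronate (not isolated) | COB(OC)c1occc1CO[Si](C)(C)C(C)(C)C | intermediate
4 | 3-({[tert-butyl(dimethyl)silyl]oxy}methyl)furan-2(5H)-one | O=C1OCC=C1CO[Si](C)(C)C(C)(C)C | intermediate
5 | tert-butyl{[3-({[tert-butyl(dimethyl)silyl]oxy}methyl)furan-2-yl]oxy}dimethylsilane | CC(C)(C)[Si](C)(C)OCc1ccoc1O[Si](C)(C)C(C)(C)C | intermediate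
6 | furan-2-carbaldehyde (furfural) | O=Cc1ccco1 | starting material
7 | rac-(5S)-3-({[tert-butyl(dimethyl)silyl]oxy}methyl)-5-[(R)-furan-2-yl(hydroxy)methyl]furan-2(5H)-one (threo racemate; the SMILES shows the enantiomer carried on) | O[C@@H](c1ccco1)[C@H]1OC(=O)C(CO[Si](C)(C)C(C)(C)C)=C1 | intermediate
8 | (5S)-3-({[tert-butyl(dimethyl)silyl]oxy}methyl)-5-[(2R)-6-hydroxy-3-oxo-3,6-dihydro-2H-pyran-2-yl]furan-2(5H)-one (anomeric mixture) | OC1C=CC(=O)[C@H](O1)[C@H]1OC(=O)C(CO[Si](C)(C)C(C)(C)C)=C1 | intermediate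
9 | (5S)-3-({[tert-butyl(dimethyl)silyl]oxy}methyl)-5-[(2R)-6-methoxy-3-oxo-3,6-dihydro-2H-pyran-2-yl]furan-2(5H)-one (anomeric mixture) | COC1C=CC(=O)[C@H](O1)[C@H]1OC(=O)C(CO[Si](C)(C)C(C)(C)C)=C1 | intermediate
10 | (5S)-3-({[tert-butyl(dimethyl)silyl]oxy}methyl)-5-[(2R)-6-methoxy-3-oxooxan-2-yl]furan-2(5H)-one (anomeric mixture) | COC1CCC(=O)[C@H](O1)[C@H]1OC(=O)C(CO[Si](C)(C)C(C)(C)C)=C1 | intermediate
11 | (5S)-3-({[tert-butyl(dimethyl)silyl]oxy}methyl)-5-[(2S)-6-methoxy-3-methylideneoxan-2-yl]furan-2(5H)-one (anomeric mixture) | COC1CCC(=C)[C@H](O1)[C@H]1OC(=O)C(CO[Si](C)(C)C(C)(C)C)=C1 | intermediate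
12 | (5S)-3-(hydroxymethyl)-5-[(2S)-6-methoxy-3-methylideneoxan-2-yl]furan-2(5H)-one (anomeric mixture) | COC1CCC(=C)[C@H](O1)[C@H]1OC(=O)C(CO)=C1 | intermediate
13 | (5S)-3-(bromomethyl)-5-[(2S)-6-methoxy-3-methylideneoxan-2-yl]furan-2(5H)-one (anomeric mixture) | COC1CCC(=C)[C@H](O1)[C@H]1OC(=O)C(CBr)=C1 | intermediate
14 | (5S)-5-[(2S)-6-methoxy-3-methylideneoxan-2-yl]-3-[(tributylstannyl)methyl]furan-2(5H)-one (anomeric mixture) | COC1CCC(=C)[C@H](O1)[C@H]1OC(=O)C(C[Sn](CCCC)(CCCC)CCCC)=C1 | intermediate
15 | but-2-yne-1,4-diol | OCC#CCO | starting material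
16 | 4-{[tert-butyl(dimethyl)silyl]oxy}but-2-yn-1-ol | CC(C)(C)[Si](C)(C)OCC#CCO | intermediate
17 | (2Z)-4-{[tert-butyl(dimethyl)silyl]oxy}-3-iodobut-2-en-1-ol | OC/C=C(/CO[Si](C)(C)C(C)(C)C)I | intermediate
18 | tert-butyl({(2Z)-2-iodo-4-[(trimethylsilyl)oxy]but-2-en-1-yl}oxy)dimethylsilane (not isolated) | C[Si](C)(C)OC/C=C(/CO[Si](C)(C)C(C)(C)C)I | intermediate
19 | (2Z)-4-{[tert-butyl(dimethyl)silyl]oxy}-3-(trimethylsilyl)but-2-en-1-ol | OC/C=C(/CO[Si](C)(C)C(C)(C)C)[Si](C)(C)C | intermediate
20 | (2Z)-4-{[tert-butyl(dimethyl)silyl]oxy}-3-(trimethylsilyl)but-2-enal | O=C/C=C(/CO[Si](C)(C)C(C)(C)C)[Si](C)(C)C | intermediate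
21 | (4R,5S)-4-[(1S,2Z)-4-{[tert-butyl(dimethyl)silyl]oxy}-1-hydroxy-3-(trimethylsilyl)but-2-en-1-yl]-5-[(2S)-6-methoxy-3-methylideneoxan-2-yl]-3-methylideneoxolan-2-one (not isolated; present in the flask as its boron alkoxide) | COC1CCC(=C)[C@H](O1)[C@H]1OC(=O)C(=C)[C@@H]1[C@H](O)/C=C(/CO[Si](C)(C)C(C)(C)C)[Si](C)(C)C | intermediate
22 | (1R,5S,6S,7R,8R,9Z)-14-{[tert-butyl(dimethyl)silyl]oxy}-1,5-epoxy-8-hydroxygermacra-4(15),9,11(13)-trien-12,6-olide | O[C@@H]1/C=C(/CO[Si](C)(C)C(C)(C)C)[C@H]2CCC(=C)[C@H](O2)[C@H]2OC(=O)C(=C)[C@@H]21 | intermediate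
23 | (1R,5S,6S,7R,8R,9Z)-14-{[tert-butyl(dimethyl)silyl]oxy}-1,5-epoxy-8-[(2-methylprop-2-enoyl)oxy]germacra-4(15),9,11(13)-trien-12,6-olide | C=C(C)C(=O)O[C@@H]1/C=C(/CO[Si](C)(C)C(C)(C)C)[C@H]2CCC(=C)[C@H](O2)[C@H]2OC(=O)C(=C)[C@@H]21 | intermediate
24 | (1R,5S,6S,7R,8R,9Z)-1,5-epoxy-14-hydroxy-8-[(2-methylprop-2-enoyl)oxy]germacra-4(15),9,11(13)-trien-12,6-olide | C=C(C)C(=O)O[C@@H]1/C=C(/CO)[C@H]2CCC(=C)[C@H](O2)[C@H]2OC(=O)C(=C)[C@@H]21 | intermediate
25 | (1R,5S,6S,7R,8R,9E)-1,5-epoxy-8-[(2-methylprop-2-enoyl)oxy]-14-oxogermacra-4(15),9,11(13)-trien-12,6-olide | C=C(C)C(=O)O[C@@H]1/C=C(/C=O)[C@H]2CCC(=C)[C@H](O2)[C@H]2OC(=O)C(=C)[C@@H]21 | intermediate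
26 | (1R,4R,5R,6S,7R,8R,9E)-1,5:4,15-diepoxy-8-[(2-methylprop-2-enoyl)oxy]-14-oxogermacra-9,11(13)-dien-12,6-olide | C=C(C)C(=O)O[C@@H]1/C=C(/C=O)[C@H]2CC[C@@]3(CO3)[C@H](O2)[C@H]2OC(=O)C(=C)[C@@H]21 | target

**Step count**
Total: 20 steps. Longest linear sequence: 16 steps (steps 1–11 and 16–20, from furan-3-ylmethanol); the enal branch (steps 12–15) has 4 steps.

**Steps most likely to fail, with fallbacks**

Step 16 (Proposed new method). The relay may break down: the oxocarbenium ion may be intercepted by the C8 oxygen of the first-formed adduct, or the vinylsilane may be protodesilylated before the ten-membered ring closes; the C8 configuration also rests on the open transition state prevailing. The fallback sets out from 14 and 20 and makes the two bonds in separate, individually known operations. Only the BF3·OEt2-promoted allylstannane–aldehyde addition is run (CH2Cl2, −78 °C, cold quench) and the open-chain alcohol 21 is isolated. It is esterified at once (methacrylic anhydride, DMAP, Et3N, CH2Cl2, 0 °C) to the C8 methacrylate of the open-chain adduct F1, whose capped oxygen can no longer trap the cation. F1 is then closed by the known Lewis-acid acetal–vinylsilane cyclisation (SnCl4, 2,6-di-tert-butyl-4-methylpyridine, CH2Cl2, 0.002 M, −40 °C). This comes back to the route at 23, and step 17 is then omitted.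

Step 11. Tin may be delivered to C7 (allylic transposition), or the π-allylpalladium intermediate may lose a β-hydride, giving the transposed stannane or a dienyl lactone instead of 14. The fallback sets out from 13 and uses a Barbier-type stannylation without palladium: Zn dust, Bu3SnCl, THF/saturated aq NH4Cl, rt. The allylzinc formed in the flask is captured by the tin chloride and the allylstannane should equilibrate to the conjugated primary isomer. It comes back to the route at 14; no new compound arises on this path (F0).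

Step 20. Oxygen may be delivered to the wrong face of C4=C15 (syn to C6) if the ten-membered ring shields the expected face. The fallback sets out from 25 and inverts the facial outcome of direct oxygen transfer by a halohydrin sequence. NBS in THF/H2O at 0 °C forms the bromonium ion on the accessible face, and water enters at C4 from the opposite face to give the C15-bromo C4-hydroxy bromohydrin F2. K2CO3 in acetone at rt then closes the epoxide and comes back to the route at 26.

**Further compounds**
F1 | step 16 | (1S,2Z)-4-{[tert-butyl(dimethyl)silyl]oxy}-1-[(3R,2S)-2-[(2S)-6-methoxy-3-methylideneoxan-2-yl]-4-methylidene-5-oxooxolan-3-yl]-3-(trimethylsilyl)but-2-en-1-yl 2-methylprop-2-enoate | COC1CCC(=C)[C@H](O1)[C@H]1OC(=O)C(=C)[C@@H]1[C@H](OC(=O)C(C)=C)/C=C(/CO[Si](C)(C)C(C)(C)C)[Si](C)(C)C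
F0 | step 11 | none | none
F2 | step 20 | (1R,4S,5R,6S,7R,8R,9E)-15-bromo-1,5-epoxy-4-hydroxy-8-[(2-methylprop-2-enoyl)oxy]-14-oxogermacra-9,11(13)-dien-12,6-olide | C=C(C)C(=O)O[C@@H]1/C=C(/C=O)[C@H]2CC[C@@](O)(CBr)[C@H](O2)[C@H]2OC(=O)C(=C)[C@@H]21
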